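**Retrosynthetic overview**

- The target is cut in one stroke at the two Diels–Alder C–C bonds and the lactone C–O bond. This gives (R)-sorbicillinol as the diene and an open-chain 3-O-enolpyruvyl-3-epi-shikimate; in the forward sense, lactonisation and the biomimetic [4+2] run in the same final operation.
- (R)-Sorbicillinol is never isolated. It is released from its acetate, made by Wessely oxidative dearomatisation of sorbicillin (from 2-methylresorcinol and sorbic acid) and resolved.
- The enolpyruvate comes from (−)-shikimic acid: BDA protection of the trans-diol, Mitsunobu inversion at C3, Rh-carbenoid O–H insertion, Horner–Wadsworth–Emmons methylenation.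
- Ring order: cyclohexene (chiral pool) → 1,4-dioxan-2-one (lactonisation) → bicyclo[2.2.2]octane with the spiro centre ([4+2]); the last two rings form in the final step.

Assumption: the preparative chiral-HPLC separation of the acetate enantiomers is counted as the purification of step 4, not as a separate step.

**Route**

Step 1
Reactants: 1 2-methylresorcinol
Product: 2 2,4-dihydroxy-3-methylbenzaldehyde
Conditions: POCl3, DMF, MeCN, 0 °C→rt; then H2O, 50 °C
Reagents that add atoms: N,N-dimethylformamide CN(C)C=O; water O
Why: Vilsmeier–Haack formylation goes to the position para to one OH and ortho to the other (C4 and C6 are equivalent), so a single aldehyde forms and no stereocentre is involved.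

Step 2
Reactants: 2 2,4-dihydroxy-3-methylbenzaldehyde
Product: 3 2,4-dimethylbenzene-1,3-diol
Conditions: H2 (3 bar), 10% Pd/C, AcOH, HCl (cat.), rt
Reagents that add atoms: none
Why: Catalytic hydrogenolysis of an ortho/para-hydroxybenzaldehyde proceeds through the benzylic alcohol to the methyl arene under acidic Pd/C conditions without touching the ring.

Step 3
Reactants: 3 2,4-dimethylbenzene-1,3-diol; 4 sorbic acid
Product: 5 sorbicillin
Conditions: BF3·OEt2 (neat), 110 °C, sealed tube, 30 min
Reagents that add atoms: none
Why: BF3-mediated Friedel–Crafts (Nencki-type) C-acylation with the free acid occurs at the only ring position that is ortho/para to both hydroxyls, and the E,E-diene is retained.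

Step 4
Reactants: 5 sorbicillin
Product: 6 (R)-sorbicillinol acetate
Conditions: Pb(OAc)4, AcOH/CH2Cl2, rt; SiO2; preparative chiral HPLC (amylose carbamate phase, hexane/i-PrOH)
Reagents that add atoms: lead(IV) acetate CC(=O)O[Pb](OC(C)=O)(OC(C)=O)OC(C)=O
Why: Wessely oxidative dearomatisation delivers acetate mainly to the methyl-bearing carbon ortho to the free 4-OH (the minor regioisomer is removed on silica); the new quaternary centre forms as a racemate and the (R)-enantiomer is secured by chiral HPLC and assigned by ECD.

Step 5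
Reactants: 7 (−)-shikimic acid
Product: 8 methyl shikimate 4,5-butane-2,3-diacetal (BDA)
Conditions: butane-2,3-dione, HC(OMe)3, CSA (cat.), MeOH, reflux
Reagents that add atoms: methanol CO; butane-2,3-dione CC(=O)C(C)=O; trimethyl orthoformate COC(OC)OC
Why: Fischer esterification and butane-2,3-diacetal formation in one pot protect only the trans-diequatorial 4,5-diol as the trans-fused dioxane with both OMe groups axial (anomeric control, acetal carbons S,S), leaving 3-OH free and the shikimate centres untouched.

Step 6
Reactants: 8 methyl shikimate 4,5-butane-2,3-diacetal (BDA)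
Product: 10 methyl 3-epi-shikimate 4,5-BDA acetal, via 3-epi 4-nitrobenzoate 9 (not isolated)
Conditions: PPh3, DIAD, 4-NO2C6H4CO2H, THF, 0 °C→rt; then MeOH, K2CO3 (cat.), rt
Reagents that add atoms: 4-nitrobenzoic acid OC(=O)c1ccc(cc1)[N+](=O)[O-]
Why: Mitsunobu reaction displaces the allylic oxyphosphonium by SN2 with clean inversion, setting C3 to S (all-trans triol pattern), and methanolysis of the activated benzoate in the same pot frees the alcohol.

Step 7
Reactants: 11 trimethyl phosphonoacetate
Product: 12 methyl 2-diazo-2-(dimethoxyphosphoryl)acetate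
Conditions: NaH, p-ABSA, THF, 0 °C→rt
Reagents that add atoms: 4-acetamidobenzenesulfonyl azide CC(=O)Nc1ccc(cc1)S(=O)(=O)N=[N+]=[N-]
Why: Regitz diazo transfer to the sodium phosphonoacetate anion gives the acceptor/acceptor diazo compound.

Step 8
Reactants: 10 methyl 3-epi-shikimate 4,5-BDA acetal; 12 methyl 2-diazo-2-(dimethoxyphosphoryl)acetate
Product: 13 3-O-[(dimethoxyphosphoryl)(methoxycarbonyl)methyl] ether of 10
Conditions: Rh2(OAc)4 (2 mol %), PhH, 80 °C, slow addition of 12
Reagents that add atoms: none
Why: Rh(II)-carbenoid O–H insertion forms the ether without breaking the C3–O bond, so the 3S configuration is retained; the new phosphonate carbon forms as both epimers and is destroyed in step 9.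

Step 9
Reactants: 13 3-O-[(dimethoxyphosphoryl)(methoxycarbonyl)methyl] ether of 10
Product: 14 3-O-(1-methoxycarbonylvinyl) ether of 10 (open-chain enolpyruvate)
Conditions: LiHMDS, THF, −78 °C; CH2O (g, from paraformaldehyde), −78→0 °C
Reagents that add atoms: formaldehyde C=O
Why: Horner–Wadsworth–Emmons olefination of the α-alkoxy phosphonate with formaldehyde gives the 2-alkoxyacrylate, the method used to install enolpyruvyl ethers on shikimate alcohols.

Step 10
Reactants: 14 3-O-(1-methoxycarbonylvinyl) ether of 10 (open-chain enolpyruvate); 6 (R)-sorbicillinol acetate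
Product: 18 target CNP0259039.2, via diol enolpyruvate 15 (not isolated), via exo-methylene lactone 16 (not isolated), via (R)-sorbicillinol 17 (not isolated)
Conditions: (i) 14, TFA/H2O 9:1, 0 °C→rt; evaporate (PhMe); CSA (10 mol %), PhMe, 4 Å MS, 70 °C; (ii) 6 (1.5 equiv), KOH (3 equiv), THF/H2O, 0 °C, 1 h, then added over 8 h to (i) in THF/1 M KH2PO4 (pH ≈ 6), 0 °C→rt, 24 h; RP-HPLC
Reagents that add atoms: none
Why: Acid frees the trans-diol and the 4-OH closes the six-membered lactone on the enolpyruvate ester (biomimetic lactonisation; 5-OH would need a seven-ring), then the quinol released by saponification adds as an electron-poor diene to the captodative exo-methylene lactone in a biomimetic intermolecular Diels–Alder reaction in which the CH2 terminus bonds to the CH end of the diene, the dienophile approaches syn to the quinol OH (anti to CH3) and the lactone C=O lies endo under the enol bridge, which sets the bridgeheads (S at C–CH3, R at C–H) and the spiro carbon (S) while the (R)-carbinol and the shikimate-derived centres are carried through unchanged; the exo adduct is removed by HPLC.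

**Compound list**

1 | 2-methylresorcinol (2-methylbenzene-1,3-diol) | Cc1c(O)cccc1O | starting material
2 | 2,4-dihydroxy-3-methylbenzaldehyde | Cc1c(O)ccc(C=O)c1O | intermediate
3 | 2,4-dimethylbenzene-1,3-diol | Cc1ccc(O)c(C)c1O | intermediate
4 | sorbic acid, (2E,4E)-hexa-2,4-dienoic acid | C/C=C/C=C/C(=O)O | starting material
5 | sorbicillin, (2E,4E)-1-(2,4-dihydroxy-3,5-dimethylphenyl)hexa-2,4-dien-1-one | C/C=C/C=C/C(=O)c1cc(C)c(O)c(C)c1O | intermediate
6 | (R)-sorbicillinol acetate, (1R)-3-[(2E,4E)-hexa-2,4-dienoyl]-4-hydroxy-1,5-dimethyl-6-oxocyclohexa-2,4-dien-1-yl acetate | C/C=C/C=C/C(=O)C1=C[C@@](C)(OC(C)=O)C(=O)C(C)=C1O | intermediate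
7 | (−)-shikimic acid, (3R,4S,5R)-3,4,5-trihydroxycyclohex-1-ene-1-carboxylic acid | OC(=O)C1=C[C@@H](O)[C@@H](O)[C@H](O)C1 | starting material
8 | methyl shikimate 4,5-butane-2,3-diacetal; methyl (2S,3S,4aR,8R,8aR)-8-hydroxy-2,3-dimethoxy-2,3-dimethyl-2,3,4a,5,8,8a-hexahydro-1,4-benzodioxine-6-carboxylate | COC(=O)C1=C[C@@H](O)[C@H]2O[C@](C)(OC)[C@@](C)(OC)O[C@@H]2C1 | intermediate
9 | 3-epi 4-nitrobenzoate of 8 (C8 inverted to S, other centres as in 8) | COC(=O)C1=C[C@H](OC(=O)c3ccc(cc3)[N+](=O)[O-])[C@H]2O[C@](C)(OC)[C@@](C)(OC)O[C@@H]2C1 | intermediate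
10 | methyl 3-epi-shikimate 4,5-BDA acetal; methyl (2S,3S,4aR,8S,8aR)-8-hydroxy-2,3-dimethoxy-2,3-dimethyl-2,3,4a,5,8,8a-hexahydro-1,4-benzodioxine-6-carboxylate | COC(=O)C1=C[C@H](O)[C@H]2O[C@](C)(OC)[C@@](C)(OC)O[C@@H]2C1 | intermediate
11 | trimethyl phosphonoacetate | COC(=O)CP(=O)(OC)OC | starting material
12 | methyl 2-diazo-2-(dimethoxyphosphoryl)acetate | COC(=O)C(=[N+]=[N-])P(=O)(OC)OC | intermediate
13 | 3-O-[(dimethoxyphosphoryl)(methoxycarbonyl)methyl] ether of 10 (both epimers at the phosphonate carbon; ring centres as in 10) | COC(=O)C1=C[C@H](OC(C(=O)OC)P(=O)(OC)OC)[C@H]2O[C@](C)(OC)[C@@](C)(OC)O[C@@H]2C1 | intermediate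
14 | 3-O-(1-methoxycarbonylvinyl) ether of 10 (open-chain enolpyruvate; ring centres as in 10) | COC(=O)C1=C[C@H](OC(=C)C(=O)OC)[C@H]2O[C@](C)(OC)[C@@](C)(OC)O[C@@H]2C1 | intermediate
15 | methyl (3S,4S,5R)-4,5-dihydroxy-3-[(3-methoxy-3-oxoprop-1-en-2-yl)oxy]cyclohex-1-ene-1-carboxylate | COC(=O)C1=C[C@H](OC(=C)C(=O)OC)[C@@H](O)[C@H](O)C1 | intermediate
16 | methyl (4aS,8R,8aS)-8-hydroxy-3-methylidene-2-oxo-2,3,4a,7,8,8a-hexahydro-1,4-benzodioxine-6-carboxylate (trans-fused exo-methylene lactone) | COC(=O)C1=C[C@@H]2OC(=C)C(=O)O[C@H]2[C@H](O)C1 | intermediate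
17 | (R)-sorbicillinol, (6R)-4-[(2E,4E)-hexa-2,4-dienoyl]-3,6-dihydroxy-2,6-dimethylcyclohexa-2,4-dien-1-one | C/C=C/C=C/C(=O)C1=C[C@@](C)(O)C(=O)C(C)=C1O | intermediate
18 | target CNP0259039.2: spiro[bicyclo[2.2.2]octane–1,4-benzodioxin-2-one] adduct; CH3 bridgehead S, CH bridgehead R, C(CH3)(OH) R with OH syn to the CH2 bridge, spiro carbon S with the lactone C=O syn to the enol bridge, ring-fusion CH–O centres S,S, CH–OH R, sorbyl enol E,E | C/C=C/C=C/C(O)=C1/C(=O)[C@@]2(C)C(=O)[C@](C)(O)[C@@H]1C[C@]21O[C@H]2C=C(C(=O)OC)C[C@@H](O)[C@@H]2OC1=O | target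

**Step count and risks**

Total: 10 steps. Longest linear sequence: 5 steps (7 → 8 → 10 → 13 → 14 → 18; the arene branch 1 → 2 → 3 → 5 → 6 → 18 is equally long).

Steps most likely to fail:

Step 10. The free quinol may dimerise faster than it finds the lactone, and the lactone and its enol ether are exposed to aqueous acid and buffer. The endo adduct also needs attack on the lactone face syn to the axial ring-fusion hydrogen at the ether carbon, so the exo adduct may dominate. The fallback sets out from 6 and from lactone 16, now isolated by chromatography after stage (i). The acetate 6, which does not self-dimerise at room temperature, is used itself as the diene with 16 in toluene at 80 °C (or at 10 kbar), again syn to the oxygen substituent and endo, to give the tertiary acetate of the target F1. Methanolysis of the unhindered acetyl group (K2CO3, MeOH, 0 °C; the spiro-lactone carbonyl is shielded by its quaternary neighbour) then returns to the route at 18.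

Step 4. The lead(IV) oxidation gives only moderate yield and a regioisomer, and chiral HPLC may not scale. The fallback sets out from 5. Pb(OAc)4 is pre-exchanged with (S)-2-methoxy-2-phenylacetic acid, so the Wessely oxidation gives diastereomeric quinol esters that are separated on silica or by crystallisation. The (1R)-quinol (S)-O-methylmandelate F2 is saponified under the KOH conditions of step 10 and the route is rejoined at 17.

Step 6. The activated allylic C3–O may eliminate towards a diene instead of being displaced. The fallback sets out from 8. Dess–Martin oxidation gives the enone, BDA-protected methyl 3-dehydroshikimate F3. Luche reduction (NaBH4, CeCl3·7H2O, MeOH, −78 °C) delivers hydride axially to give the equatorial all-trans alcohol, and the route is rejoined at 10.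

**Further compounds**

F1 | step 10 | O-acetyl derivative of 18 (acetate on the tertiary carbinol, all centres as in 18) | C/C=C/C=C/C(O)=C1/C(=O)[C@@]2(C)C(=O)[C@](C)(OC(C)=O)[C@@H]1C[C@]21O[C@H]2C=C(C(=O)OC)C[C@@H](O)[C@@H]2OC1=O
F2 | step 4 | (1R)-3-[(2E,4E)-hexa-2,4-dienoyl]-4-hydroxy-1,5-dimethyl-6-oxocyclohexa-2,4-dien-1-yl (2S)-2-methoxy-2-phenylacetate | C/C=C/C=C/C(=O)C1=C[C@@](C)(OC(=O)[C@@H](OC)c2ccccc2)C(=O)C(C)=C1O
F3 | step 6 | BDA-protected methyl 3-dehydroshikimate (8-oxo analogue of 8, other centres as in 8) | COC(=O)C1=CC(=O)[C@H]2O[C@](C)(OC)[C@@](C)(OC)O[C@@H]2C1
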